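1. 3 questions stood on one flask, and all are one quantity at 3 times: R, the ratio of J to D (a selectivity), in a closed flask where Z reacts under G held constant.

- north: Z 1.1 M; G 200 mM (held); the very flask that is asked about, followed so far
- flask: Z 1.1 M; G 200 mM (held); time 4.0 d

north run (percent of the Z charged)

| time / h | J / % | D / % | Z / % |
|---|---|---|---|
| 2.00 | 1.2 | 3.9 | 82.3 |
| 4.00 | 3.7 | 6.6 | 66.3 |
| 6.00 | 6.0 | 10.1 | 55.1 |
| 8.00 | 6.4 | 11.4 | 46.2 |
| 10.0 | 10.2 | 12.6 | 40.4 |
| 12.0 | 10.5 | 12.1 | 34.7 |

(scatter of a reading: 0.5 percentage points)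

* ratio of J to D at 1.5 h
* ratio of J to D at 12 h
* ratio of J to D at 4.0 d

- at the start none of G is in solution

2. A reading carried 0.5 percentage points, and J at 2.00 h was 1.2 %, so I pooled neighbouring readings instead of trusting single ratios. The readings at 4.00 h and 6.00 h gave R = 0.581 at 5.00 h. Those at 10.0 h and 12.0 h gave R = 0.838 at 11.0 h.

3. If J and D each change exponentially, R does too, at the difference of their rate constants, so log10 R runs straight against time. I therefore worked in powers of ten. The two pooled points gave τ = 37.7 h, the tenfold time, the time R takes to grow by a factor of 10. Two points cannot test that straightness, so I assumed it.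

4. From 11.0 h to 4.0 d lay 2.26 powers of ten, so I reckoned R near 151 at 4.0 d. Running the same line to the earlier times gave 0.469 at 1.5 h and 0.891 at 12 h.

5. The forecast gave 0.22 and 0.87 as smoothed ratios from the readings, and 15 for the last time, of which it said “the long-time ratio is large but very uncertain”. Its first and last figures were lower than mine.

6. The flask gave 0.503, 0.881 and 124. Here X is dissolved G, E a further product, and L a species formed on the way.

    Z + X ⇌ D (K = 52.0 M⁻¹, k = 0.660 M⁻¹ h⁻¹)
    Z + X ⇌ J (K = 960 M⁻¹, k = 0.320 M⁻¹ h⁻¹)
    X + D → E (k = 1.60 M⁻¹ h⁻¹)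
    G ⇌ X, rate k4*(csat - [X]) (kL = 0.290 h⁻¹)
    Z ⇌ L (K = 0.970, k = 0.0770 h⁻¹)

7. From 12 h to 4.0 d the flask's R showed a tenfold time of 39.1 h against my 37.7 h, and the neighbouring flask with 0.44 M of Z, going from 1.25 to 258, showed 36.3 h. At 4.0 d in the flask, the half-life of D by X + D → E, 0.094 d, was shorter than the 0.201 d relaxation half-life of Z + X ⇌ D, and R stood above 18.5, the ratio of the equilibrium constants for J and D, at 124.

Readings and results are simulated with constants of no real substance; noise was put on by code.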